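The decision here is to measure each flask by its exposure to free catalyst and not by its minutes.

| setting | ochre | blue | grey | violet |
|---|---|---|---|---|
| starting material | 0.50 mM | 0.50 mM | 0.50 mM | 0.50 mM |
| coupling partner | 1.20 equiv | 1.20 equiv | 1.20 equiv | 1.20 equiv |
| free catalyst | 0.012 mol% | 0.025 mol% | 0.05 mol% | 0.1 mol% |
| added ligand | 0.94 µM | 0.94 µM | 0.94 µM | 0.94 µM |
| time | 3.0 min | 3.0 min | 3.0 min | 3.0 min |

    catalyst intermediate B → catalyst intermediate C (k1 = 9860 /s)
    starting material + free catalyst → catalyst intermediate A (k2 = 3.10 × 10⁵ /M/s)
    free catalyst + added ligand ⇌ idle complex (K3 = 1.3 × 10⁶ /M, k3 = 69500 /M/s)
    coupling partner + catalyst intermediate A ⇌ catalyst intermediate B (K4 = 300 /M, k4 = 2.11 × 10⁶ /M/s)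
    catalyst intermediate C ⇌ free catalyst + target (K5 = 0.0022 M, k5 = 84.2 /s)
    starting material + catalyst intermediate B → spent catalyst (k6 = 9.31 /M/s)
    target + free catalyst ⇌ isomer of the product + free catalyst, rate k7*[free catalyst]*[target] forward; the back reaction follows from the equilibrium constant (K7 = 21.9, k7 = 29500 /M/s)

* amount of target at the end, in percent of the starting material charged for ochre, blue, grey, violet, in this order
* the shape of the row from first to last (falls all the way / hardly changes / rises, then falls / falls, then rises / rises all the way)

- percent here means starting material units held: one spent catalyst counts as two
- "hardly changes" means that all values lie within two and a half points (for a concentration: within two and a half percent of the largest)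
- run time (ochre): 3.0 min

Exposure, w, is the capture constant 3.10 × 10⁵ /M/s times the time integral of [free catalyst], so [starting material] falls as exp(−w) however the catalyst divides itself. Isomerisation consumes target through the same [free catalyst], so per unit of w it takes the selectivity factor 0.0952 times [target], with its way back neglected. With x the fraction of starting material left, target is then (x^s − x)/(1 − s), where s is that factor. Gain equals loss at the peak exposure, the logarithm of the inverse factor divided by one minus the factor: 2.60. There 7.43% of the starting material remains and target reaches 78.1%.

In the first seconds, added ligand draws free catalyst into idle complex. That exchange relaxes with a half-life of 5.83 s, shorter than the 0.62 min half-life of starting material in ochre at charged catalyst, and in ochre the ratio of idle complex to free catalyst is reckoned at 1.2 with ligand at its charge.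

Through the middle, the round turns. Coupling partner, at 1.20 equiv, stays in excess of the limiting reagent, starting material. Catalyst intermediate B moves on at 9860 /s, far faster than its loss to spent catalyst at 0.00466 /s. Catalyst intermediate C releases target at 84.2 /s, and its reckoned ratio to free catalyst is 1.84 with [starting material] at its charge and 0.227 with [target] at that same concentration. With ligand at its charge and catalyst intermediate A neglected, the reckoned share of free catalyst in the charge goes from 24.6% at the first of those ends to 40.8% at the second.

Integrating the inverse of that share up to the peak exposure gives 7.86. Dividing this by the capture constant times the charged catalyst gives the reckoned time of the peak: 7.04 min for ochre, 3.38 min for blue, 1.69 min for grey and 0.845 min for violet. Against 3.0 min, the reckoning has ochre and blue stopping before their peaks, and grey and violet running past theirs. It therefore commits to a rise and then a fall, with a reckoned top of 78.1%, but it gives no full row.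

The forecast does give one, 58%, 78%, 66% and 35%, rises, then falls, on the ground that “More catalyst overshoots into isomerisation.”

The flasks give 58.1%, 77.7%, 65.4% and 33.7%, rises, then falls, with the turn at 0.028 mol%. In blue, capture was still running at 3.00 min with 10% of the starting material left, an exposure of 2.30, short of 2.60, while isomerisation had made 12.2% isomer, and the rule gives 77.7% target. In grey, 0.41% of the starting material stood at 3.00 min, an exposure of 5.50, beyond 2.60, isomer had reached 34.2%, and the rule gives 65.0% target.

The numbers of this flask are invented.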